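**Plan**
- Retrosynthesis: the butanoyl–aryl bond of ring B is cut first (Friedel–Crafts), then the three phenols of ring B are masked as benzyl ethers, then ring A is opened across C6–C1 and C2–C3 into a silyl ketene acetal diene and hept-2-yn-4-one.
- Enabling feature: ring A (C1 butanoyl, C2 methyl, C3 bridge CH2, C4 methoxyl, C5 methyl, C6 hydroxyl) has its hydroxyl at C6 ortho and its methoxyl at C4 para to the acyl carbon C1, the oxygen pattern that a 1,1,3-trioxygenated diene and an acetylenic ketone leave behind.
- Forward, chain: 2,4,6-trihydroxytoluene is formylated, benzylated, extended by two carbons, used to acylate the enolate of methyl propanoate, O-methylated and silylated to the diene that already carries ring B; the ynone comes from butanoyl chloride and 1-propynylmagnesium bromide.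
- Forward, rings: ring B is present from the start; ring A arises in step 10; debenzylation and butanoylation of ring B finish the synthesis.
- Stereochemistry: the target has no stereocentre; only the 3Z geometry of the diene matters (set by allylic strain in the dienolate), and all transient sp3 centres are erased on aromatization.

Key step: step 10

Remark on the chemistry: the geometry of the ketene acetal double bond in 19 and 20, the enolate geometry of 10 and the configuration of the transient sp3 centres in 11, 12, 17 and 21 have no influence on the outcome; they are drawn as the expected isomer or given as mixtures.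

**Step 1**
Reactants: 1 2,4,6-trihydroxytoluene
Product: 3 2,4,6-trihydroxy-3-methylbenzaldehyde, via aryl iminium chloride 2 (not isolated)
Conditions: POCl3, DMF, EtOAc, 0 °C to rt; then H2O, 60 °C
Reagents that add atoms: N,N-dimethylformamide, CN(C)C=O; water, O
Why: Vilsmeier–Haack formylation attacks one of the two equivalent free positions of the strongly activated ring and should stop there, because the iminium group of 2 deactivates the ring towards a second attack.

**Step 2**
Reactants: 3 2,4,6-trihydroxy-3-methylbenzaldehyde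
Product: 4 2,4,6-tris(benzyloxy)-3-methylbenzaldehyde
Conditions: BnBr (3.6 equiv), K2CO3, DMF, 70 °C
Reagents that add atoms: benzyl bromide, BrCc1ccccc1
Why: Williamson ether synthesis; the formyl group lowers the carbon nucleophilicity of the phloroglucinol ring, so O-benzylation of all three phenols, the two chelated ones included at this temperature, should prevail over C-benzylation.

**Step 3**
Reactants: 4 2,4,6-tris(benzyloxy)-3-methylbenzaldehyde; 5 diethyl {2-[methoxy(methyl)amino]-2-oxoethyl}phosphonate
Product: 7 (2E)-N-methoxy-N-methyl-3-[2,4,6-tris(benzyloxy)-3-methylphenyl]prop-2-enamide, via sodium phosphonate carbanion 6 (not isolated)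
Conditions: NaH, THF, 0 °C; then 4, 0 °C to rt
Reagents that add atoms: none
Why: Horner–Wadsworth–Emmons olefination with a stabilized amide phosphonate gives the E alkene and is known to tolerate 2,6-dialkoxybenzaldehydes, which cannot enolize.

**Step 4**
Reactants: 7 (2E)-N-methoxy-N-methyl-3-[2,4,6-tris(benzyloxy)-3-methylphenyl]prop-2-enamide
Product: 8 N-methoxy-N-methyl-3-[2,4,6-tris(benzyloxy)-3-methylphenyl]propanamide
Conditions: H2 (4 atm), RhCl(PPh3)3 (5 mol %), toluene/EtOH 1:1, 50 °C
Reagents that add atoms: none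
Why: homogeneous catalytic hydrogenation with the rhodium phosphine complex saturates the disubstituted conjugated alkene and leaves aryl benzyl ethers and the N–O bond alone, both of which a heterogeneous palladium catalyst would endanger.

**Step 5**
Reactants: 8 N-methoxy-N-methyl-3-[2,4,6-tris(benzyloxy)-3-methylphenyl]propanamide; 9 methyl propanoate
Product: 12 methyl 2-methyl-3-oxo-5-[2,4,6-tris(benzyloxy)-3-methylphenyl]pentanoate (racemic), via lithium enolate of methyl propanoate 10 (not isolated), via lithium-chelated tetrahedral adduct 11 (not isolated)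
Conditions: LiN(i-Pr)2, 9 (2.5 equiv), THF, −78 °C; then 8, −78 to −20 °C; aq NH4Cl
Reagents that add atoms: none
Why: crossed Claisen-type acylation of a preformed ester enolate by an N-methoxy-N-methylamide; chelate 11 persists until the quench, so the β-keto ester is released only on work-up and neither over-addition nor enolate exchange with the acyl donor should interfere.

**Step 6**
Reactants: 12 methyl 2-methyl-3-oxo-5-[2,4,6-tris(benzyloxy)-3-methylphenyl]pentanoate
Product: 13 methyl (2E)-3-methoxy-2-methyl-5-[2,4,6-tris(benzyloxy)-3-methylphenyl]pent-2-enoate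
Conditions: HC(OMe)3 (neat), H2SO4 (cat.), rt
Reagents that add atoms: trimethyl orthoformate, COC(OC)OC
Why: acid-catalysed ketalization followed by loss of methanol (enol ether formation) should settle on the conjugated β-methoxy enoate, the standard precursor of 1,1,3-trioxygenated dienes; benzyl ethers are inert to catalytic acid.

**Step 7**
Reactants: 14 butanoyl chloride
Product: 15 N-methoxy-N-methylbutanamide
Conditions: MeNHOMe·HCl, K2CO3, CH2Cl2/H2O, 0 °C to rt
Reagents that add atoms: N,O-dimethylhydroxylamine hydrochloride, CNOC.Cl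
Why: Schotten–Baumann acylation of the hydroxylamine by a simple acid chloride is a routine amide formation.

**Step 8**
Reactants: 15 N-methoxy-N-methylbutanamide; 16 1-propynylmagnesium bromide
Product: 18 hept-2-yn-4-one, via magnesium-chelated tetrahedral adduct 17 (not isolated)
Conditions: 16 (1.2 equiv), THF, 0 °C; aq NH4Cl
Reagents that add atoms: none
Why: Weinreb ketone synthesis; the alkynyl Grignard reagent adds once because chelate 17 collapses to the ynone only on quench.

**Step 9**
Reactants: 13 methyl (2E)-3-methoxy-2-methyl-5-[2,4,6-tris(benzyloxy)-3-methylphenyl]pent-2-enoate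
Product: 20 (1E,3Z)-1,3-dimethoxy-2-methyl-1-(trimethylsilyloxy)-5-[2,4,6-tris(benzyloxy)-3-methylphenyl]penta-1,3-diene, via lithium dienolate 19 (not isolated)
Conditions: LiN(i-Pr)2, THF, −78 °C; Me3SiCl, −78 °C to rt; used crude
Reagents that add atoms: chlorotrimethylsilane, C[Si](C)(C)Cl
Why: γ-deprotonation of the β-methoxy enoate (vinylogous enolate formation) and O-silylation give the silyl ketene acetal; allylic 1,3-strain with the C2 methyl group should place the arylmethyl group trans to C2, which is the 3Z geometry needed for the s-cis conformer.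

**Step 10**
Reactants: 20 (1E,3Z)-1,3-dimethoxy-2-methyl-1-(trimethylsilyloxy)-5-[2,4,6-tris(benzyloxy)-3-methylphenyl]penta-1,3-diene; 18 hept-2-yn-4-one
Product: 23 1-{2-hydroxy-4-methoxy-3,6-dimethyl-5-[(2,4,6-tris(benzyloxy)-3-methylphenyl)methyl]phenyl}butan-1-one, via cyclohexa-1,4-diene cycloadduct 21 (not isolated), via aryl trimethylsilyl ether 22 (not isolated)
Conditions: 18 (2 equiv), toluene, 110 °C, sealed tube; then 1 M HCl, THF, rt
Reagents that add atoms: none
Why: The electron-rich diene 20 and the electron-poor ynone 18 should combine in a normal-demand Diels–Alder reaction (concerted but asynchronous, or Mukaiyama–Michael addition followed by ring closure), in which C4 of the diene bonds to the β-carbon of 18 and C1 to its α-carbon to give cyclohexa-1,4-diene 21. The closest known reaction type is the benzannulation of 1-alkoxy-1-silyloxy-3-alkoxybutadienes with acetylenic ketones and esters to resorcinol monoethers. Ring A closes as a six-membered carbocycle in a (4+2) mode, and all six ring atoms with their substituents, the bridge to ring B included, come from the two partners. The two sp3 centres of 21 form without control and both vanish when the mixed ketal carbon expels methanol and the doubly allylic hydrogen on the bridge-bearing carbon is lost, which gives silyl ether 22 and, after the acidic work-up, phenol 23. The selectivity needed is regiochemical: the diene terminus remote from the ketene acetal oxygens is the nucleophilic end, so it attacks the β-carbon of the ynone, and the butanoyl group ends up ortho to the future hydroxyl and para to the methoxyl. The 3Z geometry of 20 turns the arylmethyl group outward in the s-cis conformer, and the linear dienophile keeps crowding at the forming bonds low.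

**Step 11**
Reactants: 23 1-{2-hydroxy-4-methoxy-3,6-dimethyl-5-[(2,4,6-tris(benzyloxy)-3-methylphenyl)methyl]phenyl}butan-1-one
Product: 24 1-{2-hydroxy-4-methoxy-3,6-dimethyl-5-[(2,4,6-trihydroxy-3-methylphenyl)methyl]phenyl}butan-1-one
Conditions: H2 (1 atm), 10% Pd/C, EtOAc, rt
Reagents that add atoms: none
Why: catalytic hydrogenolysis cleaves the three aryl benzyl ethers, while the hindered, hydrogen-bonded aryl ketone and the diarylmethane should resist reduction at atmospheric pressure in a neutral solvent.

**Step 12**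
Reactants: 24 1-{2-hydroxy-4-methoxy-3,6-dimethyl-5-[(2,4,6-trihydroxy-3-methylphenyl)methyl]phenyl}butan-1-one; 25 butanoic acid
Product: 26 1-{3-[(3-butanoyl-4-hydroxy-6-methoxy-2,5-dimethylphenyl)methyl]-2,4,6-trihydroxy-5-methylphenyl}butan-1-one (target CNP0189103.0)
Conditions: 25 (3 equiv), BF3·OEt2, 60 °C; then H2O/MeOH, 50 °C
Reagents that add atoms: none
Why: Friedel–Crafts acylation of a phloroglucinol with a carboxylic acid and BF3·OEt2 should take place at the only unsubstituted ring carbon, which lies between two hydroxyls of ring B; ring A has no free position and any O-acylation is reversible under these conditions.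

**Compound list**
1 | 2,4,6-trihydroxytoluene | Cc1c(O)cc(O)cc1O | starting material
2 | [(2,4,6-trihydroxy-3-methylphenyl)methylidene]dimethyliminium chloride | C[N+](C)=Cc1c(O)c(C)c(O)cc1O.[Cl-] | intermediate
3 | 2,4,6-trihydroxy-3-methylbenzaldehyde | O=Cc1c(O)c(C)c(O)cc1O | intermediate
4 | 2,4,6-tris(benzyloxy)-3-methylbenzaldehyde | O=Cc1c(OCc2ccccc2)c(C)c(OCc2ccccc2)cc1OCc1ccccc1 | intermediate
5 | diethyl {2-[methoxy(methyl)amino]-2-oxoethyl}phosphonate | CCOP(=O)(CC(=O)N(C)OC)OCC | starting material
6 | sodium salt of the carbanion of 5 | CCOP(=O)(OCC)[CH-]C(=O)N(C)OC.[Na+] | intermediate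
7 | (2E)-N-methoxy-N-methyl-3-[2,4,6-tris(benzyloxy)-3-methylphenyl]prop-2-enamide | CON(C)C(=O)/C=C/c1c(OCc2ccccc2)c(C)c(OCc2ccccc2)cc1OCc1ccccc1 | intermediate
8 | N-methoxy-N-methyl-3-[2,4,6-tris(benzyloxy)-3-methylphenyl]propanamide | CON(C)C(=O)CCc1c(OCc2ccccc2)c(C)c(OCc2ccccc2)cc1OCc1ccccc1 | intermediate
9 | methyl propanoate | CCC(=O)OC | starting material
10 | lithium enolate of methyl propanoate (methyl cis to methoxyl) | C/C=C(\OC)O[Li] | intermediate
11 | lithium alkoxide of methyl 3-hydroxy-3-[methoxy(methyl)amino]-2-methyl-5-[2,4,6-tris(benzyloxy)-3-methylphenyl]pentanoate (mixture of diastereomers) | COC(=O)C(C)C(O[Li])(CCc1c(OCc2ccccc2)c(C)c(OCc2ccccc2)cc1OCc1ccccc1)N(C)OC | intermediate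
12 | methyl 2-methyl-3-oxo-5-[2,4,6-tris(benzyloxy)-3-methylphenyl]pentanoate (racemic) | COC(=O)C(C)C(=O)CCc1c(OCc2ccccc2)c(C)c(OCc2ccccc2)cc1OCc1ccccc1 | intermediate
13 | methyl (2E)-3-methoxy-2-methyl-5-[2,4,6-tris(benzyloxy)-3-methylphenyl]pent-2-enoate | COC(=O)/C(C)=C(/OC)CCc1c(OCc2ccccc2)c(C)c(OCc2ccccc2)cc1OCc1ccccc1 | intermediate
14 | butanoyl chloride | CCCC(Cl)=O | starting material
15 | N-methoxy-N-methylbutanamide | CCCC(=O)N(C)OC | intermediate
16 | 1-propynylmagnesium bromide | CC#C[Mg]Br | starting material
17 | bromomagnesium alkoxide of 4-[methoxy(methyl)amino]hept-2-yn-4-ol (racemic) | CCCC(O[Mg]Br)(C#CC)N(C)OC | intermediate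
18 | hept-2-yn-4-one | CCCC(=O)C#CC | intermediate
19 | lithium (1Z,3Z)-1,3-dimethoxy-2-methyl-5-[2,4,6-tris(benzyloxy)-3-methylphenyl]penta-1,3-dien-1-olate | [Li]O/C(OC)=C(C)/C(OC)=C/Cc1c(OCc2ccccc2)c(C)c(OCc2ccccc2)cc1OCc1ccccc1 | intermediate
20 | (1E,3Z)-1,3-dimethoxy-2-methyl-1-(trimethylsilyloxy)-5-[2,4,6-tris(benzyloxy)-3-methylphenyl]penta-1,3-diene | C[Si](C)(C)O/C(OC)=C(C)/C(OC)=C/Cc1c(OCc2ccccc2)c(C)c(OCc2ccccc2)cc1OCc1ccccc1 | intermediate
21 | 1-{4,6-dimethoxy-2,5-dimethyl-6-(trimethylsilyloxy)-3-[(2,4,6-tris(benzyloxy)-3-methylphenyl)methyl]cyclohexa-1,4-dien-1-yl}butan-1-one (mixture of diastereomers) | CCCC(=O)C1=C(C)C(Cc2c(OCc3ccccc3)c(C)c(OCc3ccccc3)cc2OCc2ccccc2)C(OC)=C(C)C1(OC)O[Si](C)(C)C | intermediate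
22 | 1-{4-methoxy-3,6-dimethyl-2-(trimethylsilyloxy)-5-[(2,4,6-tris(benzyloxy)-3-methylphenyl)methyl]phenyl}butan-1-one | CCCC(=O)c1c(C)c(Cc2c(OCc3ccccc3)c(C)c(OCc3ccccc3)cc2OCc2ccccc2)c(OC)c(C)c1O[Si](C)(C)C | intermediate
23 | 1-{2-hydroxy-4-methoxy-3,6-dimethyl-5-[(2,4,6-tris(benzyloxy)-3-methylphenyl)methyl]phenyl}butan-1-one | CCCC(=O)c1c(C)c(Cc2c(OCc3ccccc3)c(C)c(OCc3ccccc3)cc2OCc2ccccc2)c(OC)c(C)c1O | intermediate
24 | 1-{2-hydroxy-4-methoxy-3,6-dimethyl-5-[(2,4,6-trihydroxy-3-methylphenyl)methyl]phenyl}butan-1-one | CCCC(=O)c1c(C)c(Cc2c(O)c(C)c(O)cc2O)c(OC)c(C)c1O | intermediate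
25 | butanoic acid | CCCC(=O)O | starting material
26 | 1-{3-[(3-butanoyl-4-hydroxy-6-methoxy-2,5-dimethylphenyl)methyl]-2,4,6-trihydroxy-5-methylphenyl}butan-1-one (CNP0189103.0) | CCCC(=O)c1c(C)c(Cc2c(O)c(C)c(O)c(C(=O)CCC)c2O)c(OC)c(C)c1O | target

**Step count**
Total: 12 steps. Longest linear sequence: 10 steps (steps 1–6 and 9–12); steps 7 and 8 form the two-step branch to ynone 18.

**Steps most likely to fail**

1. Step 10. The cycloaddition of a tetrasubstituted diene with an internal alkyne may be slow at 110 °C, so that silyl migration or protodesilylation of the diene back to 13 outruns ring closure. The mixed ketal of 21 may also partly lose silanol instead of methanol. Fallback: setting out again from diene 20, the more electrophilic but-2-ynal (CC#CC=O) would take the place of 18 in the same cycloaddition (toluene, rt to 60 °C, then 1 M HCl) and should give 2-hydroxy-4-methoxy-3,6-dimethyl-5-[(2,4,6-tris(benzyloxy)-3-methylphenyl)methyl]benzaldehyde F1. Addition of n-PrMgBr (3 equiv, THF, 0 °C) would lead to racemic 1-{2-hydroxy-4-methoxy-3,6-dimethyl-5-[(2,4,6-tris(benzyloxy)-3-methylphenyl)methyl]phenyl}butan-1-ol F2. Oxidation of this benzylic alcohol with MnO2 (CH2Cl2, rt) comes back to the route at 23.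

2. Step 12. Under hot Lewis acid the electron-rich ring B may be protonated at its bridge-bearing carbon, which would cleave or scramble the diarylmethane link before acylation deactivates the ring. The reaction may also stall at O-acylated or boron-chelated stages. Fallback: setting out from 24, a Houben–Hoesch reaction with butanenitrile (ZnCl2, HCl gas, Et2O, 0 °C) would attach the four-carbon unit at low temperature as the ketiminium salt 1-{3-[(3-butanoyl-4-hydroxy-6-methoxy-2,5-dimethylphenyl)methyl]-2,4,6-trihydroxy-5-methylphenyl}butan-1-iminium chloride F3. Hydrolysis of this salt in warm water comes back to the route at 26.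

3. Step 6. Ketalization of the α-branched β-keto ester may stop short, or the elimination may deliver the deconjugated enol ether or a geometric isomer of 13 that resists the γ-deprotonation of step 9. Fallback: setting out from 12, silylation (Me3SiCl, Et3N, toluene, rt) would give methyl 2-methyl-3-(trimethylsilyloxy)-5-[2,4,6-tris(benzyloxy)-3-methylphenyl]pent-2-enoate F4 (E/Z mixture, either isomer serves). A second enolization and silylation (LiN(i-Pr)2, Me3SiCl, THF, −78 °C) would give (3Z)-1-methoxy-2-methyl-1,3-bis(trimethylsilyloxy)-5-[2,4,6-tris(benzyloxy)-3-methylphenyl]penta-1,3-diene F5. Cycloaddition of this diene with 18 under the conditions of step 10, followed by acidic work-up, should give the resorcinol 1-{2,4-dihydroxy-3,6-dimethyl-5-[(2,4,6-tris(benzyloxy)-3-methylphenyl)methyl]phenyl}butan-1-one F6. MeI (1.05 equiv) and K2CO3 in acetone would methylate only the hydroxyl that is not hydrogen-bonded to the ketone, which comes back to the route at 23.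

**Further compounds**
F1 | step 10 | 2-hydroxy-4-methoxy-3,6-dimethyl-5-[(2,4,6-tris(benzyloxy)-3-methylphenyl)methyl]benzaldehyde | O=Cc1c(C)c(Cc2c(OCc3ccccc3)c(C)c(OCc3ccccc3)cc2OCc2ccccc2)c(OC)c(C)c1O
F2 | step 10 | 1-{2-hydroxy-4-methoxy-3,6-dimethyl-5-[(2,4,6-tris(benzyloxy)-3-methylphenyl)methyl]phenyl}butan-1-ol (racemic) | CCCC(O)c1c(C)c(Cc2c(OCc3ccccc3)c(C)c(OCc3ccccc3)cc2OCc2ccccc2)c(OC)c(C)c1O
F3 | step 12 | 1-{3-[(3-butanoyl-4-hydroxy-6-methoxy-2,5-dimethylphenyl)methyl]-2,4,6-trihydroxy-5-methylphenyl}butan-1-iminium chloride | CCCC(=[NH2+])c1c(O)c(Cc2c(C)c(C(=O)CCC)c(O)c(C)c2OC)c(O)c(C)c1O.[Cl-]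
F4 | step 6 | methyl 2-methyl-3-(trimethylsilyloxy)-5-[2,4,6-tris(benzyloxy)-3-methylphenyl]pent-2-enoate (E/Z mixture) | COC(=O)C(C)=C(CCc1c(OCc2ccccc2)c(C)c(OCc2ccccc2)cc1OCc1ccccc1)O[Si](C)(C)C
F5 | step 6 | (3Z)-1-methoxy-2-methyl-1,3-bis(trimethylsilyloxy)-5-[2,4,6-tris(benzyloxy)-3-methylphenyl]penta-1,3-diene (mixture at the ketene acetal) | COC(O[Si](C)(C)C)=C(C)/C(O[Si](C)(C)C)=C/Cc1c(OCc2ccccc2)c(C)c(OCc2ccccc2)cc1OCc1ccccc1
F6 | step 6 | 1-{2,4-dihydroxy-3,6-dimethyl-5-[(2,4,6-tris(benzyloxy)-3-methylphenyl)methyl]phenyl}butan-1-one | CCCC(=O)c1c(C)c(Cc2c(OCc3ccccc3)c(C)c(OCc3ccccc3)cc2OCc2ccccc2)c(O)c(C)c1O
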